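**Retrosynthetic overview**
- Feature: the C9 ketone and C4 (a carbinol in the target, a ketone earlier) are 1,5-related through C10, C1 and C5. This is the trace of a retro-aldol cleavage of C5–C9 in a cyclobutane C1–C5–C9–C10, which comes from a [2+2] of a 2-acylcyclopentanone enol acetate (C5=C9) with its tethered alkene C1=C10.
- Ring order: the carbocycle C5–C9 comes from the silyloxycyclopentenone. The photocycloaddition closes the five-membered ring C1–C5 and the cyclobutane. The retro-aldol step merges the four- and five-membered rings into the seven-membered ring.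
- The C7 silyloxy centre fixes C1 and then leaves by E1cB. The double bond is moved by base to C5=C6, which also differentiates the two ketones.
- Stereo relay: CBS carbinol at C4, then OH-directed hydrogenation (C5), then isopropyl addition to the trans-fused ketone (C4), then C4–OH-directed reduction of a C6 ketone (C6).
- Enone C7=C8(CH3)–C9=O: C8 methylation and dehydrogenation (the C10 side is blocked by quaternary C1), then γ-oxidation at C6. Anisoylation comes last.

Key step: step 5

Numbering used throughout: C1 quaternary methyl carbon, C2 and C3 CH2, C4 isopropyl carbinol, C5 ring-fusion CH, C6 ester carbon, C7=C8(CH3), C9 ketone, C10 CH2. β is the face of the C1 methyl and the C4 hydroxyl. α is the face of C5–H, C6–O and the isopropyl group. The target is (1R,4R,5S,6S).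

Remark on the chemistry: the C7 silyloxy group ends up on the α face, which is the face that must later receive C5–H and C6–O. In a C5=C6 enone, CH3 and C10 on C1 flank both π faces almost alike. A hydroboration next to that group and an isopropyl addition to the enone are therefore not relied on. C5, C4 and C6 are each set by a directed or 1,2-controlled step.

Assumption: centres that are erased later (C5 in 6 and 10–12, C8 in 22) are left open in the SMILES.

**Step 1**
Reactants: 1 4-methylpent-4-enoic acid
Product: 2 1-(4-methylpent-4-enoyl)-1H-benzotriazole
Conditions: 1H-benzotriazole, DCC, CH2Cl2, 0 °C → rt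
Reagents that add atoms: 1H-benzotriazole, c1ccc2[nH]nnc2c1
Why: Carbodiimide coupling gives an N-acylbenzotriazole, a neutral acyl donor known to C-acylate ketone enolates, and the 1,1-disubstituted alkene is not touched.

**Step 2**
Reactants: 3 (S)-4-(tert-butyldimethylsilyloxy)cyclopent-2-en-1-one
Product: 4 (R)-4-(tert-butyldimethylsilyloxy)-1-[dimethyl(phenyl)silyloxy]cyclopent-1-ene
Conditions: PhMe2SiH, RhCl(PPh3)3 (1 mol %), THF, 50 °C
Reagents that add atoms: dimethylphenylsilane, C[SiH](C)c1ccccc1
Why: Rh-catalysed 1,4-hydrosilylation of an enone with a monohydrosilane fixes the enol double bond at C9=C5, away from the silyloxy carbon, so no enolate able to expel that group is formed and C7 is untouched (the descriptor changes only through priorities).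

**Step 3**
Reactants: 4 silyl enol ether; 2 1-(4-methylpent-4-enoyl)-1H-benzotriazole
Product: 6 (4R)-2-(4-methylpent-4-enoyl)-4-(tert-butyldimethylsilyloxy)cyclopentan-1-one (keto/enol mixture), via lithium enolate 5 (not isolated)
Conditions: MeLi, THF, 0 °C; cannulated into 2, THF, −78 °C; aq NH4Cl
Reagents that add atoms: none
Why: Si–O cleavage by MeLi releases the regiodefined lithium enolate, and inverse addition to the acylbenzotriazole gives Claisen-type C-acylation at C5 faster than proton exchange; the new C5 centre is labile and irrelevant.

**Step 4**
Reactants: 6 β-diketone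
Product: 7 (4R)-2-(4-methylpent-4-enoyl)-4-(tert-butyldimethylsilyloxy)cyclopent-1-en-1-yl acetate
Conditions: AcCl, pyridine, CH2Cl2, 0 °C → rt
Reagents that add atoms: acetyl chloride, CC(=O)Cl
Why: This is O-acylation of a β-diketone; acyl transfer through pyridine lets the acetyl group settle on the ring oxygen, which keeps the tetrasubstituted double bond endocyclic and the ketone acyclic, as known for 2-acylcyclopentanones.

**Step 5**
Reactants: 7 enol acetate
Product: 8 tricyclic cyclobutyl acetate (cyclobutane C1–C5–C9–C10 cis-fused to the cyclopentanone C1–C5 and to the cyclopentane C5–C9; C9 acetoxy; C7 silyloxy anti to the cyclobutane)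
Conditions: hν (medium-pressure Hg lamp, Pyrex, λ > 290 nm), degassed cyclohexane (5 mM), 15 °C
Reagents that add atoms: none
Why: Pyrex-filtered light excites the β-acetoxy enone (C4=O conjugated with C5=C9) and, after intersystem crossing, its triplet attacks the C1=C10 alkene held three atoms from C5, giving a 1,4-biradical that closes after spin inversion. The closest known reaction is the intramolecular enone–alkene [2+2] photocycloaddition of β-diketone enol esters, the first half of the de Mayo reaction, known for 2-(alk-4-enoyl)cycloalkanone enol esters. The cyclopentanone ring C1–C5 closes first by 5-exo attack of C5 on C1 (rule of five), and the cyclobutane then closes by C9–C10 radical combination, which gives the straight and not the crossed adduct. C1, C5 and C9 are locked to one another because a three-atom tether and a four-membered ring tolerate only cis fusions, so the only open choice is the face of the cyclopentene. That facial selectivity is what the step needs: the chain should fold over the face anti to the C7 tert-butyldimethylsilyloxy group, which puts the C1 methyl on the later β face, (R) at C1. The syn adduct is a diastereomer and is removed here by chromatography, so the optical purity of the later C7-free compounds does not depend on the size of the bias.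

**Step 6**
Reactants: 8 photoadduct
Product: 11 cycloheptenone (C4=O; C9=O; C7=C8; C1 methyl β; C5 epimers), via cyclobutanol 9 (not isolated), via silyloxy dione 10 (not isolated)
Conditions: K2CO3, MeOH, 0 °C → rt
Reagents that add atoms: none
Why: Methanolysis frees a cyclobutanol β to the C4 ketone, whose retro-aldol cleavage of C5–C9 (second half of the de Mayo reaction) is driven by strain release, and the β-silyloxy ketone so formed loses silanolate by E1cB; C1 is untouched.

**Step 7**
Reactants: 11 cycloheptenone
Product: 13 (R)-alkylidenecyclopentanone (C4=O conjugated with C5=C6; C9 saturated ketone), via deconjugated enone 12 (not isolated)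
Conditions: DBU (0.5 equiv), toluene, 100 °C
Reagents that add atoms: none
Why: Base-catalysed prototropic equilibration through dienolates (out of conjugation to C6=C7, then into conjugation with C4) should drain the weakly conjugated disubstituted cycloheptenone into the planar trisubstituted 2-alkylidenecyclopentanone, and quaternary C1 stops any further migration.

**Step 8**
Reactants: 13 alkylidenecyclopentanone
Product: 14 C9 ethylene ketal of 13
Conditions: TMSOCH2CH2OTMS, TMSOTf (5 mol %), CH2Cl2, −78 → −30 °C; pyridine
Reagents that add atoms: 1,2-bis(trimethylsilyloxy)ethane, C[Si](C)(C)OCCO[Si](C)(C)C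
Why: Silyl-triflate-catalysed ketalisation with the bis-silylated glycol at low temperature takes saturated ketones and leaves conjugated enones, so only C9 is masked and the double bond does not move.

**Step 9**
Reactants: 14 enone ketal
Product: 15 (4R)-allylic alcohol (C4–OH α; C5=C6)
Conditions: (S)-Me-CBS (20 mol %), catecholborane, toluene, −78 °C; aq NaOH
Reagents that add atoms: none
Why: In this CBS reduction the oxazaborolidine treats the fully substituted C5 as the large group and C3H2 as the small one, so reagent control (the substrate has almost no bias of its own) should give the α-carbinol, and any material of the wrong C1 series becomes a separable diastereomer.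

**Step 10**
Reactants: 15 allylic alcohol
Product: 16 trans-fused alcohol (C4–OH α; C5–H α)
Conditions: H2 (1 atm), [Ir(cod)(PCy3)(py)]PF6 (5 mol %), CH2Cl2, rt
Reagents that add atoms: none
Why: In this hydroxyl-directed hydrogenation the cationic iridium binds the α-hydroxyl and delivers H2 to the same face of the trisubstituted alkene, which sets C5–H α and hence the trans ring fusion under kinetic control.

**Step 11**
Reactants: 16 alcohol
Product: 17 trans-fused C4 ketone (C9 ketal)
Conditions: TPAP (5 mol %), NMO, 4 Å MS, CH2Cl2, rt
Reagents that add atoms: none
Why: The Ley–Griffith oxidation is neutral, so the ketal survives and the kinetically set C5 centre meets neither acid nor strong base.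

**Step 12**
Reactants: 17 trans-fused ketone; 18 isopropylmagnesium chloride
Product: 19 tertiary alcohol (C4–OH β; isopropyl α; C9 ketal)
Conditions: i-PrMgCl, CeCl3, THF, −78 → 0 °C; aq NH4Cl
Reagents that add atoms: isopropylmagnesium chloride, CC(C)[Mg]Cl
Why: This is an organocerium 1,2-addition, whose low basicity suppresses enolisation, C5 epimerisation and β-hydride reduction; in the trans-fused ketone the C1 methyl stands axial over the β face and C5 offers only H on the α face, so isopropyl enters from α (as nucleophiles do on steroid D-ring ketones) and leaves the hydroxyl β.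

**Step 13**
Reactants: 19 ketal
Product: 20 hydroxy ketone (C9=O)
Conditions: AcOH–THF–H2O, 40 °C
Reagents that add atoms: water, O
Why: Mild acid hydrolysis of the dioxolane is used, too weak to ionise the tertiary carbinol.

**Step 14**
Reactants: 20 hydroxy ketone
Product: 22 C8-methyl ketone (C8 epimers), via dilithio enolate 21 (not isolated)
Conditions: LDA (2.2 equiv), THF, −78 °C; MeI, −78 → −30 °C; aq NH4Cl
Reagents that add atoms: iodomethane, CI
Why: This is a kinetic enolate alkylation: LDA takes the OH proton and then the unhindered C8–H rather than the neopentyl C10–H (as with 3,3-dialkylcycloalkanones), and the new C8 centre becomes sp2 in the next step.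

**Step 15**
Reactants: 22 methyl ketone
Product: 23 enone (C7=C8(CH3)–C9=O)
Conditions: IBX, DMSO–PhF, 70 °C
Reagents that add atoms: none
Why: IBX dehydrogenates the ketone through its enol; C1 carries no hydrogen, so nothing can be lost on the C10 side and only C7=C8 can form, and the tertiary alcohol is inert.

**Step 16**
Reactants: 23 enone
Product: 24 enedione (C6=O; C7=C8(CH3); C9=O)
Conditions: Pd(OH)2/C (5 mol %), t-BuOOH, K2CO3 (0.25 equiv), CH2Cl2, 4 °C → rt
Reagents that add atoms: tert-butyl hydroperoxide, CC(C)(C)OO
Why: This is the Pd(OH)2/C–hydroperoxide oxidation of α,β-enones to 1,4-enediones, in which the peroxy radical abstracts the γ-hydrogen at C6 and the peroxide collapses to the ketone; C5 should stay trans, since that isomer keeps C6 away from the α-isopropyl group and holds the C4–OH···O=C6 hydrogen bond.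

**Step 17**
Reactants: 24 enedione
Product: 25 lancerodiol (C4–OH β; C6–OH α)
Conditions: Me4NBH(OAc)3, MeCN–AcOH, −30 °C
Reagents that add atoms: none
Why: In this Evans–Saksena reduction, acetate exchange binds boron to the β C4 hydroxyl and hydride passes through a six-membered transition state to the β face of C6=O, which sets C6–OH α, while the C9 enone has no hydroxyl in reach and is not reduced by this weak hydride.

**Step 18**
Reactants: 25 lancerodiol; 26 4-methoxybenzoyl chloride
Product: 27 lancerodiol p-methoxybenzoate
Conditions: 4-MeOC6H4COCl, Et3N, DMAP (cat.), CH2Cl2, 0 °C → rt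
Reagents that add atoms: 4-methoxybenzoyl chloride, COc1ccc(cc1)C(Cl)=O
Why: DMAP-catalysed acylation selects the secondary allylic C6–OH over the hindered tertiary C4–OH, and no stereocentre is touched.

**Compound list**
1 | 4-methylpent-4-enoic acid | C=C(C)CCC(=O)O | starting material
2 | 1-(4-methylpent-4-enoyl)-1H-benzotriazole | C=C(C)CCC(=O)n1nnc2ccccc12 | intermediate
3 | (S)-4-(tert-butyldimethylsilyloxy)cyclopent-2-en-1-one | O=C1C=C[C@@H](O[Si](C)(C)C(C)(C)C)C1 | starting material
4 | (R)-4-(tert-butyldimethylsilyloxy)-1-[dimethyl(phenyl)silyloxy]cyclopent-1-ene | C[Si](C)(c1ccccc1)OC2=CC[C@@H](O[Si](C)(C)C(C)(C)C)C2 | intermediate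
5 | lithium (R)-4-(tert-butyldimethylsilyloxy)cyclopent-1-en-1-olate (not isolated) | [Li]OC1=CC[C@@H](O[Si](C)(C)C(C)(C)C)C1 | intermediate
6 | (4R)-2-(4-methylpent-4-enoyl)-4-(tert-butyldimethylsilyloxy)cyclopentan-1-one | C=C(C)CCC(=O)C1C[C@@H](O[Si](C)(C)C(C)(C)C)CC1=O | intermediate
7 | (4R)-2-(4-methylpent-4-enoyl)-4-(tert-butyldimethylsilyloxy)cyclopent-1-en-1-yl acetate | CC(=O)OC1=C(C(=O)CCC(C)=C)C[C@@H](O[Si](C)(C)C(C)(C)C)C1 | intermediate
8 | tricyclic cyclobutyl acetate photoadduct | CC(=O)O[C@]12C[C@H](O[Si](C)(C)C(C)(C)C)C[C@]13C(=O)CC[C@]3(C)C2 | intermediate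
9 | tricyclic cyclobutanol (not isolated) | O[C@]12C[C@H](O[Si](C)(C)C(C)(C)C)C[C@]13C(=O)CC[C@]3(C)C2 | intermediate
10 | 7α-silyloxy hydroazulene-4,9-dione (not isolated) | O=C1CC[C@]2(C)CC(=O)C[C@H](O[Si](C)(C)C(C)(C)C)CC12 | intermediate
11 | hydroazul-7-ene-4,9-dione (cycloheptenone) | O=C1CC[C@]2(C)CC(=O)C=CCC12 | intermediate
12 | hydroazul-6-ene-4,9-dione (not isolated) | O=C1CC[C@]2(C)CC(=O)CC=CC12 | intermediate
13 | (R)-hydroazul-5-ene-4,9-dione (alkylidenecyclopentanone) | O=C1CC[C@]2(C)CC(=O)CCC=C12 | intermediate
14 | C9 ethylene ketal of 13 | O=C1CC[C@]2(C)CC3(OCCO3)CCC=C12 | intermediate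
15 | (4R)-allylic alcohol, C4–OH α | O[C@@H]1CC[C@]2(C)CC3(OCCO3)CCC=C12 | intermediate
16 | trans-fused alcohol, C4–OH α, C5–H α | O[C@@H]1CC[C@]2(C)CC3(OCCO3)CCC[C@@H]12 | intermediate
17 | trans-fused C4 ketone, C9 ketal | O=C1CC[C@]2(C)CC3(OCCO3)CCC[C@@H]12 | intermediate
18 | isopropylmagnesium chloride | CC(C)[Mg]Cl | starting material
19 | 4β-hydroxy-4α-isopropyl C9 ketal | CC(C)[C@]1(O)CC[C@]2(C)CC3(OCCO3)CCC[C@@H]12 | intermediate
20 | 4β-hydroxy-4α-isopropyl C9 ketone | CC(C)[C@]1(O)CC[C@]2(C)CC(=O)CCC[C@@H]12 | intermediate
21 | dilithio alkoxide-enolate (C8=C9, not isolated) | CC(C)[C@]1(O[Li])CC[C@]2(C)CC(O[Li])=CCC[C@@H]12 | intermediate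
22 | C8-methyl ketone | CC(C)[C@]1(O)CC[C@]2(C)CC(=O)C(C)CC[C@@H]12 | intermediate
23 | 8-methyl-7-en-9-one | CC(C)[C@]1(O)CC[C@]2(C)CC(=O)C(C)=CC[C@@H]12 | intermediate
24 | 8-methyl-7-ene-6,9-dione | CC(C)[C@]1(O)CC[C@]2(C)CC(=O)C(C)=CC(=O)[C@@H]12 | intermediate
25 | lancerodiol | CC(C)[C@]1(O)CC[C@]2(C)CC(=O)C(C)=C[C@H](O)[C@@H]12 | intermediate
26 | 4-methoxybenzoyl chloride | COc1ccc(cc1)C(Cl)=O | starting material
27 | lancerodiol p-methoxybenzoate, (1R,4R,5S,6S) | COc1ccc(C(=O)O[C@H]2C=C(C)C(=O)C[C@@]3(C)CC[C@@](O)(C(C)C)[C@H]23)cc1 | target

Total step count: 18. Longest linear sequence: 17 (steps 2–18, from 3).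

**Steps most likely to fail**

Step 5. The silyloxy group stands two bonds from either reacting ring carbon and may sort the two faces only weakly. The excited enol ester may also be drained by a photochemical 1,3-acetyl shift or by crossed closure. The fallback sets out from 6 and comes back at 11. The diketone 6 is irradiated as such (Pyrex, cyclohexane). Its hydrogen-bonded ring enol is then the chromophore, which is the classical de Mayo mode, and no acyl group is present to migrate. Cyclobutanol 9 opens in the flask to 10, which is now isolated so that the C1/C7 diastereomers can be separated. K2CO3 in MeOH then gives 11.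

Step 7. The double-bond migration may stop at an equilibrium mixture, or base-induced transannular condensation may consume the dione. The fallback sets out from 11 and comes back at 14. Ethylene glycol (one equivalent), p-TsOH and benzene under water removal ketalise the conjugated C9 carbonyl, with the usual shift of the double bond out of conjugation (as for steroidal 4-en-3-ones). This gives the C9-dioxolane with C6=C7 F1. Its alkene lies β,γ to the free C4 ketone only, and catalytic DBU at room temperature moves it into conjugation to give 14. An equilibrium between two enones is thus replaced by removal of C9 from the π system.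

Step 16. The radical oxidation may stall at the hindered C6, or the carbonate may trigger epimerisation at C5 or retro-aldol opening of the new β-hydroxy ketone. The fallback sets out from 23 and comes back at 24. TBSOTf and Et3N give the extended dienol silyl ether F2. Buffered m-CPBA attacks its terminal C6=C7 bond (vinylogous Rubottom oxidation, as for steroidal 3,5-dienol ethers) to give the 6-hydroxy enone F3 as C6 epimers. MnO2 then oxidises the allylic alcohol to 24. Any α-epimer in F3 is 25 itself and can go on directly.

**Further compounds**
F0 | step 5 | none | none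
F1 | step 7 | C9 ethylene ketal with C6=C7 and free C4 ketone | O=C1CC[C@]2(C)CC3(OCCO3)CC=CC12
F2 | step 16 | C9 tert-butyldimethylsilyl dienol ether (C8=C9, C6=C7) | CC(C)[C@]1(O)CC[C@]2(C)CC(O[Si](C)(C)C(C)(C)C)=C(C)C=C[C@@H]12
F3 | step 16 | 6-hydroxy-8-methyl-7-en-9-one, C6 epimers | CC(C)[C@]1(O)CC[C@]2(C)CC(=O)C(C)=CC(O)[C@@H]12
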